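**Retrosynthetic overview**

1. The route rests on the Z-2-ene-1,4-diol O–C3–C4(C15)=C5–C6–O of the ten-membered ring (germacrane numbering). This unit is the ring-opened form of a 4,7-dihydro-1,3,2-dioxasilepine, so C4=C5 is cut by ring-closing metathesis of the diisopropylsilylene acetal of a C3 isopropenyl carbinol and a C6 vinyl carbinol.
2. After the tether: the C1–O–C10 oxirane comes from the E olefin (last step), the C8 ester from a Mitsunobu inversion, and the C7–C8 bond from an intramolecular Nozaki–Hiyama allylation of an α-(bromomethyl)butenolide onto the C8 aldehyde.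
3. The bromomethylbutenolide is made from the α-methylene lactone by nucleophilic epoxidation, bromide opening and dehydration, because Br2 would attack C1=C10 before the enoate.
4. Fragments: the C3 carbinol from but-3-yn-1-ol (carboalumination/oxirane, isopropenyl Grignard, CBS reduction); the C6 carbinol from acrolein and ethyl 2-(bromomethyl)acrylate (zinc Barbier, Sharpless kinetic resolution).
5. Ring order: seven-membered dioxasilepine (temporary, step 10), γ-lactone (step 11), ten-membered carbocycle (step 18), oxirane (step 21).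

Key step: step 10

Assumption: locants C1–C15 follow germacrane numbering (C1–C10 ring, C11–C13 lactone carbons, C14 on C10, C15 on C4), and the chromium allylation is assumed to pass through the closed chair transition state and give the 8S alcohol, so the C8 ester is introduced with inversion.

**Route**

Step 1
Reactants: 1 but-3-yn-1-ol
Product: 2 1-[(but-3-yn-1-yloxy)methyl]-4-methoxybenzene
Conditions: NaH (1.05 equiv), PMBCl, Bu4NI (cat.), THF/DMF, 0 °C → rt
Reagents that add atoms: 4-methoxybenzyl chloride, COc1ccc(CCl)cc1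
Why: Williamson etherification in which one equivalent of NaH removes only the O–H; the PMB ether survives organoaluminium, fluoride and mild acid and is later removed oxidatively.

Step 2
Reactants: 2 1-[(but-3-yn-1-yloxy)methyl]-4-methoxybenzene; 3 trimethylaluminium; 4 oxirane
Product: 7 (3E)-6-[(4-methoxybenzyl)oxy]-4-methylhex-3-en-1-ol, via alkenyldimethylalane 5 (not isolated), via lithium alkenylalanate 6 (not isolated)
Conditions: Me3Al, Cp2ZrCl2 (25 mol %), CH2Cl2, 0 °C → rt; evaporate; n-BuLi, hexane/THF, −78 → 0 °C; oxirane, 0 °C → rt; aq. HCl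
Reagents that add atoms: none
Why: Negishi zirconium-catalysed carboalumination adds CH3 and Al syn across the terminal alkyne with Al at the terminus, and the derived alanate opens oxirane with retention, which fixes the E C1=C10 olefin with its C14 methyl.

Step 3
Reactants: 7 (3E)-6-[(4-methoxybenzyl)oxy]-4-methylhex-3-en-1-ol
Product: 8 (3E)-6-[(4-methoxybenzyl)oxy]-4-methylhex-3-enal
Conditions: Dess–Martin periodinane, NaHCO3, CH2Cl2, 0 °C; used crude
Reagents that add atoms: none
Why: Dess–Martin oxidation under buffered neutral conditions, the usual way to obtain a β,γ-unsaturated aldehyde without moving the olefin into conjugation.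

Step 4
Reactants: 8 (3E)-6-[(4-methoxybenzyl)oxy]-4-methylhex-3-enal; 9 isopropenylmagnesium bromide
Product: 10 rac-(5E)-8-[(4-methoxybenzyl)oxy]-2,6-dimethylocta-1,5-dien-3-ol
Conditions: THF, −78 → −40 °C; H2O
Reagents that add atoms: none
Why: Grignard 1,2-addition at low temperature, where addition outruns enolisation of the aldehyde; the C3 carbinol forms as the racemate and its configuration is set in step 6.

Step 5
Reactants: 10 rac-(5E)-8-[(4-methoxybenzyl)oxy]-2,6-dimethylocta-1,5-dien-3-ol
Product: 11 (5E)-8-[(4-methoxybenzyl)oxy]-2,6-dimethylocta-1,5-dien-3-one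
Conditions: Dess–Martin periodinane, NaHCO3, CH2Cl2, 0 °C
Reagents that add atoms: none
Why: Dess–Martin oxidation of the allylic alcohol; the buffered, non-basic medium should keep the skipped C1=C10 olefin out of conjugation with the new enone.

Step 6
Reactants: 11 (5E)-8-[(4-methoxybenzyl)oxy]-2,6-dimethylocta-1,5-dien-3-one
Product: 12 (3R,5E)-8-[(4-methoxybenzyl)oxy]-2,6-dimethylocta-1,5-dien-3-ol
Conditions: (S)-2-methyl-CBS-oxazaborolidine (20 mol %), catecholborane, toluene, −78 °C; aq. work-up
Reagents that add atoms: none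
Why: Corey–Bakshi–Shibata reduction in which the isopropenyl group acts as the large and the CH2 group as the small substituent, so the (S)-catalyst should deliver hydride to the face that gives the 3R alcohol.

Step 7
Reactants: 13 acrolein; 14 ethyl 2-(bromomethyl)prop-2-enoate
Product: 16 rac-ethyl 4-hydroxy-2-methylidenehex-5-enoate, via 2-(ethoxycarbonyl)allylzinc bromide 15 (not isolated)
Conditions: Zn dust, THF/sat. aq. NH4Cl, 0 °C → rt; neutral work-up
Reagents that add atoms: none
Why: Zinc Barbier allylation, 1,2 to acrolein; the γ-hydroxy ethyl ester is isolated without acid so that it does not lactonise, and the C6 carbinol is racemic at this stage.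

Step 8
Reactants: 16 rac-ethyl 4-hydroxy-2-methylidenehex-5-enoate
Product: 17 ethyl (4S)-4-hydroxy-2-methylidenehex-5-enoate
Conditions: Ti(OiPr)4, D-(−)-DIPT, t-BuOOH (0.6 equiv), 4 Å MS, CH2Cl2, −20 °C; stopped at about 55 % conversion
Reagents that add atoms: none
Why: Sharpless kinetic resolution of a secondary allylic alcohol; with D-(−)-DIPT the R enantiomer should be epoxidised faster at its vinyl group (the acrylate olefin is inert), leaving the 4S alcohol (C6).

Step 9
Reactants: 17 ethyl (4S)-4-hydroxy-2-methylidenehex-5-enoate; 18 dichlorodi(propan-2-yl)silane; 12 (3R,5E)-8-[(4-methoxybenzyl)oxy]-2,6-dimethylocta-1,5-dien-3-ol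
Product: 20 ethyl (4S)-4-{[{[(3R,5E)-8-[(4-methoxybenzyl)oxy]-2,6-dimethylocta-1,5-dien-3-yl]oxy}di(propan-2-yl)silyl]oxy}-2-methylidenehex-5-enoate, via chlorosilyl ether 19 (not isolated)
Conditions: 17, iPr2SiCl2 (3 equiv), imidazole, CH2Cl2, 0 °C; excess silane off in vacuo; 12, imidazole, DMAP (cat.), CH2Cl2/DMF, rt
Reagents that add atoms: none
Why: Stepwise silyl ether formation; excess dichlorosilane gives the monoalkoxy chlorosilane and the second carbinol then displaces the remaining chloride, so symmetrical bis-ethers are avoided and no stereocentre is touched.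

Step 10
Reactants: 20 mixed diisopropylsilylene bis-allylic ether
Product: 21 ethyl 2-{[(4R,7S)-4-{(2E)-5-[(4-methoxybenzyl)oxy]-3-methylpent-2-en-1-yl}-5-methyl-2,2-di(propan-2-yl)-4,7-dihydro-1,3,2-dioxasilepin-7-yl]methyl}prop-2-enoate
Conditions: Grubbs second-generation catalyst (5–10 mol %), CH2Cl2 (0.005 M), 40 °C
Reagents that add atoms: none
Why: Ring-closing olefin metathesis: the ruthenium alkylidene loads on the monosubstituted C5 vinyl group, adds to the C4 isopropenyl group through a ruthenacyclobutane, and cycloreversion forms C4=C5 and a ruthenium methylidene that leaves as ethene. The closest known reaction type is silicon-tethered RCM of bis-allylic dialkylsilylene acetals to 4,7-dihydro-1,3,2-dioxasilepines, including cases that form trisubstituted olefins. The one ring closed is the seven-membered O–Si–O–C3–C4=C5–C6 ring, made by joining the terminal alkene carbons of the 1,8-diene held by the silicon acetal. No stereocentre is created; C3 (R) and C6 (S) come from 12 and 17 and are untouched. The step needs Z geometry and chemoselectivity among five olefins: Z is enforced because a seven-membered ring cannot hold an E olefin, and only the vinyl/isopropenyl pair can close an unstrained ring, since the electron-poor acrylate methylene could only give a cyclobutene and the trisubstituted C1=C10 olefin only a cyclobutene or an eight-membered ring with loss of a disubstituted alkylidene. High dilution suppresses cross-metathesis dimers.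

Step 11
Reactants: 21 dioxasilepine
Product: 23 (5S)-5-{(1Z,3R,5E)-3-hydroxy-8-[(4-methoxybenzyl)oxy]-2,6-dimethylocta-1,5-dien-1-yl}-3-methylideneoxolan-2-one, via acyclic diol ester 22 (not isolated)
Conditions: TBAF/AcOH (1:1), THF, 0 °C → rt; then PPTS (cat.), toluene, 50 °C
Reagents that add atoms: none
Why: Fluoride cleavage of the dialkoxysilane followed by acid-catalysed lactonisation (5-exo-trig acyl substitution); only the C6 hydroxyl can form a five-membered ring with the ester, the C3 hydroxyl stays free, and both carbinol centres are untouched.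

Step 12
Reactants: 23 hydroxy α-methylene lactone
Product: 24 (5S)-5-{(1Z,3R,5E)-3-{[tert-butyl(dimethyl)silyl]oxy}-8-[(4-methoxybenzyl)oxy]-2,6-dimethylocta-1,5-dien-1-yl}-3-methylideneoxolan-2-one
Conditions: TBSOTf, 2,6-lutidine, CH2Cl2, −78 °C
Reagents that add atoms: tert-butyldimethylsilyl triflate, CC(C)(C)[Si](C)(C)OS(=O)(=O)C(F)(F)F
Why: Silylation with a silyl triflate and a hindered, non-nucleophilic base that does not add to the methylene lactone; the TBS ether guards C3–OH against thionyl chloride and the Mitsunobu step.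

Step 13
Reactants: 24 TBS-protected α-methylene lactone
Product: 25 (6S)-6-{(1Z,3R,5E)-3-{[tert-butyl(dimethyl)silyl]oxy}-8-[(4-methoxybenzyl)oxy]-2,6-dimethylocta-1,5-dien-1-yl}-1,5-dioxaspiro[2.4]heptan-4-one (both epimers at the spiro carbon C11)
Conditions: t-BuOOH (anhydrous, decane), DBU, ClCH2CH2Cl, 0 °C → rt
Reagents that add atoms: tert-butyl hydroperoxide, CC(C)(C)OO
Why: Weitz–Scheffer nucleophilic epoxidation; the hydroperoxide anion adds only to the electron-poor exocyclic methylene and the enolate closes the oxirane, so the two trisubstituted olefins are untouched and the C11 epimers converge in step 15.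

Step 14
Reactants: 25 spiro-epoxy lactone
Product: 26 (5S)-3-(bromomethyl)-5-{(1Z,3R,5E)-3-{[tert-butyl(dimethyl)silyl]oxy}-8-[(4-methoxybenzyl)oxy]-2,6-dimethylocta-1,5-dien-1-yl}-3-hydroxyoxolan-2-one (both C11 epimers)
Conditions: LiBr, AcOH, THF, rt
Reagents that add atoms: lithium bromide, [Li+].[Br-]
Why: Halide opening of a glycidic ester; bromide attacks the unhindered CH2 (C13) of the acid-activated epoxide by SN2 and leaves the tertiary C11 hydroxyl.

Step 15
Reactants: 26 bromohydrin lactone
Product: 27 (5R)-3-(bromomethyl)-5-{(1Z,3R,5E)-3-{[tert-butyl(dimethyl)silyl]oxy}-8-[(4-methoxybenzyl)oxy]-2,6-dimethylocta-1,5-dien-1-yl}furan-2(5H)-one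
Conditions: SOCl2, pyridine, CH2Cl2, −20 → 0 °C; short contact time
Reagents that add atoms: none
Why: Dehydration of a tertiary α-hydroxy lactone through its chlorosulfite (E2); loss of a C7 hydrogen gives the endocyclic conjugated butenolide, the same regiochemistry as the dehydrohalogenation of α-bromo-α-(bromomethyl)-γ-lactones, and pyridine is too weak a base to epimerise C6 (the descriptor changes to R only because the CIP ranking changes).

Step 16
Reactants: 27 PMB-protected bromomethylbutenolide
Product: 28 (5R)-3-(bromomethyl)-5-[(1Z,3R,5E)-3-{[tert-butyl(dimethyl)silyl]oxy}-8-hydroxy-2,6-dimethylocta-1,5-dien-1-yl]furan-2(5H)-one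
Conditions: DDQ, CH2Cl2/pH 7 buffer, 0 °C
Reagents that add atoms: none
Why: Oxidative cleavage of the p-methoxybenzyl ether by DDQ (hydride abstraction, then hydrolysis of the hemiacetal), which leaves the TBS ether, the allylic bromide and the olefins alone.

Step 17
Reactants: 28 hydroxy bromomethylbutenolide
Product: 29 (3E,6R,7Z)-8-[(2R)-4-(bromomethyl)-5-oxo-2,5-dihydrofuran-2-yl]-6-{[tert-butyl(dimethyl)silyl]oxy}-3,7-dimethylocta-3,7-dienal
Conditions: Dess–Martin periodinane, NaHCO3, CH2Cl2, 0 °C; used at once
Reagents that add atoms: none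
Why: Dess–Martin oxidation of the homoallylic primary alcohol under buffered conditions should give the β,γ-unsaturated C8 aldehyde without moving C1=C10 into conjugation.

Step 18
Reactants: 29 aldehyde bromomethylbutenolide
Product: 31 (3R,6R,7R,8S)-3-{[tert-butyl(dimethyl)silyl]oxy}-8-hydroxygermacra-1(10)E,4Z,11(13)-trien-12,6-olide, via allylchromium(III) dichloride 30 (not isolated)
Conditions: CrCl2 (8 equiv), THF, rt, slow addition of 29 (final 2 mM); aq. work-up
Reagents that add atoms: none
Why: Intramolecular Nozaki–Hiyama (chromium Barbier) allylation: the allylchromium formed at C13 adds through C7 to the C8 aldehyde in a closed six-membered chair transition state and re-forms the C11=C13 methylene; C8 should bond to the butenolide face anti to the C5 substituent on C6 (trans lactone, 7R), and with the aldehyde chain equatorial the ring-locked allyl geometry (C6 trans to C13) should give the 8S (8α) alcohol.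

Step 19
Reactants: 31 macrocyclic 8S alcohol; 32 3-methylbutanoic acid
Product: 33 (3R,6R,7R,8R)-3-{[tert-butyl(dimethyl)silyl]oxy}-8-(3-methylbutanoyloxy)germacra-1(10)E,4Z,11(13)-trien-12,6-olide
Conditions: PPh3, DIAD (betaine pre-formed), toluene, 0 °C → rt
Reagents that add atoms: none
Why: Mitsunobu esterification; SN2 displacement of the C8 oxyphosphonium by the carboxylate inverts C8 from S to R, and H-7 is cis to the leaving group so anti-elimination toward C7 is not available.

Step 20
Reactants: 33 TBS-protected isovalerate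
Product: 34 (3R,6R,7R,8R)-3-hydroxy-8-(3-methylbutanoyloxy)germacra-1(10)E,4Z,11(13)-trien-12,6-olide
Conditions: HF·pyridine, pyridine, THF, 0 °C → rt
Reagents that add atoms: none
Why: Fluoride-mediated cleavage of the silyl ether under buffered conditions that the ester, the methylene lactone and both olefins tolerate; no epoxide is present yet, so no acid-sensitive group is exposed.

Step 21
Reactants: 34 hydroxy diene lactone
Product: 35 CNP0300193.1, (1R,3R,6R,7R,8R,10R)-1,10-epoxy-3-hydroxy-8-(3-methylbutanoyloxy)germacra-4Z,11(13)-dien-12,6-olide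
Conditions: dimethyldioxirane (1.1 equiv, acetone), CH2Cl2, −40 → −20 °C
Reagents that add atoms: dimethyldioxirane, CC1(C)OO1
Why: Electrophilic epoxidation; C1=C10 is the most electron-rich olefin (C4=C5 carries two allylic C–O bonds, the enoate is electron-poor), and attack on its peripheral face in the conformer with C14 on the β face (syn to H-6) should give the 1R,10R trans-epoxide, while the neutral reagent avoids transannular opening by the C3 hydroxyl.

**Compound list**

1 | but-3-yn-1-ol | C#CCCO | starting material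
2 | 1-[(but-3-yn-1-yloxy)methyl]-4-methoxybenzene | C#CCCOCc1ccc(OC)cc1 | intermediate
3 | trimethylaluminium | C[Al](C)C | starting material
4 | oxirane | C1CO1 | starting material
5 | (E)-alkenyldimethylalane from 2 | C[Al](C)/C=C(\C)CCOCc1ccc(OC)cc1 | intermediate (not isolated)
6 | lithium n-butyl(dimethyl)alkenylalanate | [Li+].CCCC[Al-](C)(C)/C=C(\C)CCOCc1ccc(OC)cc1 | intermediate (not isolated)
7 | (3E)-6-[(4-methoxybenzyl)oxy]-4-methylhex-3-en-1-ol | OCC/C=C(\C)CCOCc1ccc(OC)cc1 | intermediate
8 | (3E)-6-[(4-methoxybenzyl)oxy]-4-methylhex-3-enal | O=CC/C=C(\C)CCOCc1ccc(OC)cc1 | intermediate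
9 | isopropenylmagnesium bromide | C=C(C)[Mg]Br | starting material
10 | rac-(5E)-8-[(4-methoxybenzyl)oxy]-2,6-dimethylocta-1,5-dien-3-ol | C=C(C)C(O)C/C=C(\C)CCOCc1ccc(OC)cc1 | intermediate
11 | (5E)-8-[(4-methoxybenzyl)oxy]-2,6-dimethylocta-1,5-dien-3-one | C=C(C)C(=O)C/C=C(\C)CCOCc1ccc(OC)cc1 | intermediate
12 | (3R,5E)-8-[(4-methoxybenzyl)oxy]-2,6-dimethylocta-1,5-dien-3-ol | C=C(C)[C@H](O)C/C=C(\C)CCOCc1ccc(OC)cc1 | intermediate
13 | acrolein | C=CC=O | starting material
14 | ethyl 2-(bromomethyl)prop-2-enoate | C=C(CBr)C(=O)OCC | starting material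
15 | 2-(ethoxycarbonyl)allylzinc bromide | C=C(C[Zn]Br)C(=O)OCC | intermediate (not isolated)
16 | rac-ethyl 4-hydroxy-2-methylidenehex-5-enoate | C=CC(O)CC(=C)C(=O)OCC | intermediate
17 | ethyl (4S)-4-hydroxy-2-methylidenehex-5-enoate | C=C[C@@H](O)CC(=C)C(=O)OCC | intermediate
18 | dichlorodi(propan-2-yl)silane | CC(C)[Si](Cl)(Cl)C(C)C | starting material
19 | ethyl (4S)-4-{[chlorodi(propan-2-yl)silyl]oxy}-2-methylidenehex-5-enoate | C=C[C@@H](O[Si](Cl)(C(C)C)C(C)C)CC(=C)C(=O)OCC | intermediate (not isolated)
20 | mixed diisopropylsilylene bis-ether of 17 (C6, S) and 12 (C3, R) | C=C(C)[C@@H](C/C=C(\C)CCOCc1ccc(OC)cc1)O[Si](C(C)C)(C(C)C)O[C@H](C=C)CC(=C)C(=O)OCC | intermediate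
21 | (4R,7S)-4,7-dihydro-1,3,2-dioxasilepine with the C1–C2, C8–C10 chain on ring C4 and the acrylate arm on ring C7 | CCOC(=O)C(=C)C[C@H]1/C=C(/C)[C@@H](C/C=C(\C)CCOCc2ccc(OC)cc2)O[Si](C(C)C)(C(C)C)O1 | intermediate
22 | ethyl (4S,5Z,7R,9E)-4,7-dihydroxy-12-[(4-methoxybenzyl)oxy]-6,10-dimethyl-2-methylidenedodeca-5,9-dienoate | CCOC(=O)C(=C)C[C@H](O)/C=C(/C)[C@H](O)C/C=C(\C)CCOCc1ccc(OC)cc1 | intermediate (not isolated)
23 | (5S)-5-{(1Z,3R,5E)-3-hydroxy-8-[(4-methoxybenzyl)oxy]-2,6-dimethylocta-1,5-dien-1-yl}-3-methylideneoxolan-2-one | C=C1C[C@@H](/C=C(/C)[C@H](O)C/C=C(\C)CCOCc2ccc(OC)cc2)OC1=O | intermediate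
24 | TBS ether of 23 at C3–OH | C=C1C[C@@H](/C=C(/C)[C@H](O[Si](C)(C)C(C)(C)C)C/C=C(\C)CCOCc2ccc(OC)cc2)OC1=O | intermediate
25 | spiro-epoxy lactone (C11 epimers) | O=C1O[C@H](/C=C(/C)[C@H](O[Si](C)(C)C(C)(C)C)C/C=C(\C)CCOCc2ccc(OC)cc2)CC13CO3 | intermediate
26 | α-hydroxy-α-(bromomethyl) lactone (C11 epimers) | O=C1O[C@H](/C=C(/C)[C@H](O[Si](C)(C)C(C)(C)C)C/C=C(\C)CCOCc2ccc(OC)cc2)CC1(O)CBr | intermediate
27 | (5R)-3-(bromomethyl)butenolide, C8 as PMB ether | BrCC1=C[C@@H](/C=C(/C)[C@H](O[Si](C)(C)C(C)(C)C)C/C=C(\C)CCOCc2ccc(OC)cc2)OC1=O | intermediate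
28 | (5R)-3-(bromomethyl)butenolide, C8 as primary alcohol | BrCC1=C[C@@H](/C=C(/C)[C@H](O[Si](C)(C)C(C)(C)C)C/C=C(\C)CCO)OC1=O | intermediate
29 | (3E,6R,7Z)-8-[(2R)-4-(bromomethyl)-5-oxo-2,5-dihydrofuran-2-yl]-6-{[tert-butyl(dimethyl)silyl]oxy}-3,7-dimethylocta-3,7-dienal | BrCC1=C[C@@H](/C=C(/C)[C@H](O[Si](C)(C)C(C)(C)C)C/C=C(\C)CC=O)OC1=O | intermediate
30 | allylchromium(III) dichloride from 29 | Cl[Cr](Cl)CC1=C[C@@H](/C=C(/C)[C@H](O[Si](C)(C)C(C)(C)C)C/C=C(\C)CC=O)OC1=O | intermediate (not isolated)
31 | (3R,6R,7R,8S)-3-{[tert-butyl(dimethyl)silyl]oxy}-8-hydroxygermacra-1(10)E,4Z,11(13)-trien-12,6-olide | C=C1C(=O)O[C@@H]2/C=C(/C)[C@H](O[Si](C)(C)C(C)(C)C)C/C=C(\C)C[C@H](O)[C@@H]12 | intermediate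
32 | 3-methylbutanoic acid | CC(C)CC(=O)O | starting material
33 | (3R,6R,7R,8R)-3-{[tert-butyl(dimethyl)silyl]oxy}-8-(3-methylbutanoyloxy)germacra-1(10)E,4Z,11(13)-trien-12,6-olide | C=C1C(=O)O[C@@H]2/C=C(/C)[C@H](O[Si](C)(C)C(C)(C)C)C/C=C(\C)C[C@@H](OC(=O)CC(C)C)[C@@H]12 | intermediate
34 | (3R,6R,7R,8R)-3-hydroxy-8-(3-methylbutanoyloxy)germacra-1(10)E,4Z,11(13)-trien-12,6-olide | C=C1C(=O)O[C@@H]2/C=C(/C)[C@H](O)C/C=C(\C)C[C@@H](OC(=O)CC(C)C)[C@@H]12 | intermediate
35 | CNP0300193.1 | C=C1C(=O)O[C@@H]2/C=C(/C)[C@H](O)C[C@H]3O[C@]3(C)C[C@@H](OC(=O)CC(C)C)[C@@H]12 | target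

**Step count**

Total: 21 steps. Longest linear sequence: 19 steps (from but-3-yn-1-ol: steps 1–6 and 9–21).

**Steps most likely to fail**

Step 18 (chromium allylation closing the ten-membered ring). Intermolecular allylation may outrun ring closure at the heterogeneous chromium stage and give oligomers. The β,γ-unsaturated aldehyde may isomerise into conjugation, or the allylchromium may undergo 1,4-elimination with opening of the lactone. The fallback replaces the Barbier reaction by an intramolecular allylboration of an isolable allylboronate, which is unimolecular and needs no reductant. It sets out from 27. Palladium-catalysed borylation of the allylic bromide with bis(pinacolato)diboron should give the PMB-protected allylboronate F1. DDQ then gives the hydroxy allylboronate F2, and Dess–Martin oxidation gives the aldehyde allylboronate F3. F3 is cyclised at high dilution in warm toluene with catalytic Sc(OTf)3, through the same closed chair transition state. Aqueous work-up returns the route at 31.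

Step 19 (Mitsunobu inversion at C8). Displacement at the hindered C8 oxyphosphonium may be slow with the weakly acidic aliphatic acid. Elimination toward C9 or addition of the phosphine to the methylene lactone may then take over. The fallback separates activation from displacement and sets out from 31. Mesylation (MsCl, pyridine, CH2Cl2, 0 °C) should give the 8α-methanesulfonate F4. SN2 displacement with caesium 3-methylbutanoate (from 32 and Cs2CO3) and 18-crown-6 in toluene at 90 °C inverts C8 and returns the route at 33.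

Step 21 (final epoxidation). The reagent may attack the other face of C1=C10 if the conformer with C14 on the α face is populated. The free C3 hydroxyl may direct oxidation to C4=C5, or it may open the new oxirane across the ring. The fallback moves the epoxidation in front of the desilylation and puts the face selection under catalyst control; it sets out from 33. Shi epoxidation (D-fructose-derived ketone, Oxone, buffered MeCN/dimethoxymethane/water, 0 °C), which gives R,R epoxides from E-trisubstituted olefins, should give the silyl-protected epoxide F5. Buffered TBAF/AcOH then removes the TBS group and returns the route at 35.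

**Further compounds**

F1 | step 18 | (5R)-3-[(4,4,5,5-tetramethyl-1,3,2-dioxaborolan-2-yl)methyl]butenolide, C8 as PMB ether, C3 as TBS ether | CC1(C)OB(CC2=C[C@@H](/C=C(/C)[C@H](O[Si](C)(C)C(C)(C)C)C/C=C(\C)CCOCc3ccc(OC)cc3)OC2=O)OC1(C)C
F2 | step 18 | (5R)-3-[(pinacolboryl)methyl]butenolide, C8 as primary alcohol | CC1(C)OB(CC2=C[C@@H](/C=C(/C)[C@H](O[Si](C)(C)C(C)(C)C)C/C=C(\C)CCO)OC2=O)OC1(C)C
F3 | step 18 | (5R)-3-[(pinacolboryl)methyl]butenolide, C8 as aldehyde | CC1(C)OB(CC2=C[C@@H](/C=C(/C)[C@H](O[Si](C)(C)C(C)(C)C)C/C=C(\C)CC=O)OC2=O)OC1(C)C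
F4 | step 19 | 8α-methanesulfonate of 31 (all centres as in 31) | C=C1C(=O)O[C@@H]2/C=C(/C)[C@H](O[Si](C)(C)C(C)(C)C)C/C=C(\C)C[C@H](OS(C)(=O)=O)[C@@H]12
F5 | step 21 | 3-O-TBS ether of 35 | C=C1C(=O)O[C@@H]2/C=C(/C)[C@H](O[Si](C)(C)C(C)(C)C)C[C@H]3O[C@]3(C)C[C@@H](OC(=O)CC(C)C)[C@@H]12
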